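**Plan**
The chromone is cut at O1–C8a, C4–C4a and O1–C2, after the C3 hydroxyl is taken back to C3–H; this leaves a 3,5-bis(benzyloxy)benzyne (ring A) and an arylpropiolic acid that carries the benzodioxane.
This is possible because on ring A the ring oxygen O1 (on C8a) and the carbonyl carbon C4 (on C4a) are ortho neighbours and C4a has the C5 oxygen on its other side, which is the pattern a 3-alkoxybenzyne leaves when it inserts into the O–C(=O) bond of an acid.
The benzodioxane is cut at its aryl C8a–O1 bond (fluoride displacement para to a nitrile) and at its C2–C3 bond (glycolate aldol with O-benzylvanillin).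
Forward: aldol, auxiliary removal, dioxane ring closure, nitrile to aldehyde to alkyne to propiolic acid, then the pyranone ring in the aryne step, then C3 hydroxylation and hydrogenolysis.
Both stereocentres (2R,3R) come from one Evans syn aldol on (S)-4-benzyloxazolidin-2-one; the ring closure retains them and no later step touches them.

Key step: step 13

Remark: compounds 1, 9, 11 and 13 are taken as purchasable; stannylene acetal 18 is drawn as its monomer, and epoxide 29 is expected as two diastereomers at its new centres, which are erased within the same step.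

**Route**

Step 1
Reactants: 1 3,5-bis(benzyloxy)phenol
Product: 2 3,5-bis(benzyloxy)phenyl N-isopropylcarbamate
Conditions: i-PrNCO, Et3N (cat.), CH2Cl2, rt
Reagents that add atoms: isopropyl isocyanate, CC(C)N=C=O
Why: Amine-catalysed addition of the phenol to the isocyanate (carbamoylation) should give the N-monoalkyl carbamate, which directs ortho-metalation and can later be removed under mild base.

Step 2
Reactants: 2 3,5-bis(benzyloxy)phenyl N-isopropylcarbamate
Product: 6 3,5-bis(benzyloxy)-2-(trimethylsilyl)phenyl N-isopropylcarbamate, via N-silyl carbamate 3 (not isolated), via aryllithium 4 (not isolated), via bis-silyl carbamate 5 (not isolated)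
Conditions: TMSOTf, TMEDA, Et2O, 0 °C → rt; n-BuLi, TMEDA, −78 °C; TMSCl, −78 °C → rt; aq. NaHSO4
Reagents that add atoms: chlorotrimethylsilane, C[Si](C)(C)Cl
Why: In-situ N-silylation masks the N–H, so directed ortho-metalation should occur between the carbamate and a benzyloxy group (the two such positions are equivalent by symmetry), the aryllithium is silylated by TMSCl and the N–Si bond is hydrolysed on work-up.

Step 3
Reactants: 6 3,5-bis(benzyloxy)-2-(trimethylsilyl)phenyl N-isopropylcarbamate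
Product: 8 3,5-bis(benzyloxy)-2-(trimethylsilyl)phenyl trifluoromethanesulfonate, via silylphenol 7 (not isolated)
Conditions: DBU, Et2NH, MeCN, 40 °C; then PhNTf2, rt
Reagents that add atoms: N-phenylbis(trifluoromethanesulfonimide), O=S(=O)(N(c1ccccc1)S(=O)(=O)C(F)(F)F)C(F)(F)F
Why: Base-induced E1cB loss of isopropyl isocyanate (trapped by Et2NH as a urea) frees the o-silylphenoxide, which is triflated in the same flask, the usual one-pot carbamate cleavage/sulfonylation route to o-silylaryl triflates.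

Step 4
Reactants: 9 (S)-4-benzyloxazolidin-2-one
Product: 10 (S)-4-benzyl-3-(bromoacetyl)oxazolidin-2-one
Conditions: n-BuLi, THF, −78 °C; BrCH2COBr, −78 → 0 °C
Reagents that add atoms: bromoacetyl bromide, BrCC(Br)=O
Why: N-Acylation of the lithiated oxazolidinone at the acyl bromide should be much faster than substitution at the alkyl bromide at low temperature.

Step 5
Reactants: 10 (S)-4-benzyl-3-(bromoacetyl)oxazolidin-2-one; 11 4-fluoro-3-hydroxybenzonitrile
Product: 12 (S)-4-benzyl-3-[(5-cyano-2-fluorophenoxy)acetyl]oxazolidin-2-one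
Conditions: K2CO3, acetone, rt
Reagents that add atoms: none
Why: Williamson ether synthesis, in which the weakly basic cyanofluorophenoxide should displace the activated α-bromide by SN2 at room temperature without attacking the imide or an aryl fluoride.

Step 6
Reactants: 12 (S)-4-benzyl-3-[(5-cyano-2-fluorophenoxy)acetyl]oxazolidin-2-one; 13 4-(benzyloxy)-3-methoxybenzaldehyde
Product: 16 (4S)-4-benzyl-3-[(2S,3R)-3-(4-benzyloxy-3-methoxyphenyl)-2-(5-cyano-2-fluorophenoxy)-3-hydroxypropanoyl]oxazolidin-2-one, via boron enolate 14 (not isolated), via boron aldolate 15 (not isolated)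
Conditions: Bu2BOTf, i-Pr2NEt, CH2Cl2, −78 → 0 °C; 13, −78 → 0 °C; then pH 7 KH2PO4/K2HPO4 buffer, MeOH, H2O2, 0 °C
Reagents that add atoms: none
Why: Evans syn glycolate aldol, in which the Z boron enolate reacts through a Zimmerman–Traxler chair with the oxazolidinone carbonyl turned away and the aldehyde on the face opposite the auxiliary benzyl group, which sets C2 as S and C3 as R with the aryloxy and hydroxyl groups syn.

Step 7
Reactants: 16 (4S)-4-benzyl-3-[(2S,3R)-3-(4-benzyloxy-3-methoxyphenyl)-2-(5-cyano-2-fluorophenoxy)-3-hydroxypropanoyl]oxazolidin-2-one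
Product: 17 3-{[(1R,2R)-1-(4-benzyloxy-3-methoxyphenyl)-1,3-dihydroxypropan-2-yl]oxy}-4-fluorobenzonitrile
Conditions: LiBH4, H2O (1 equiv), Et2O/THF, 0 °C
Reagents that add atoms: none
Why: Reductive removal of the auxiliary, in which LiBH4 should reduce the activated exocyclic imide carbonyl to the primary alcohol while nitrile and aryl fluoride stay inert at 0 °C and the oxazolidinone is recovered.

Step 8
Reactants: 17 3-{[(1R,2R)-1-(4-benzyloxy-3-methoxyphenyl)-1,3-dihydroxypropan-2-yl]oxy}-4-fluorobenzonitrile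
Product: 19 3-{[(1R,2R)-3-(benzyloxy)-1-(4-benzyloxy-3-methoxyphenyl)-1-hydroxypropan-2-yl]oxy}-4-fluorobenzonitrile, via stannylene acetal 18 (not isolated)
Conditions: Bu2SnO, PhMe, reflux (Dean–Stark); then BnBr, Bu4NI, PhMe, 90 °C
Reagents that add atoms: benzyl bromide, BrCc1ccccc1
Why: Regioselective O-alkylation through the dibutylstannylene acetal, which activates the less hindered primary oxygen so that benzyl bromide under iodide catalysis should ether the CH2OH group and leave the benzylic hydroxyl free for ring closure.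

Step 9
Reactants: 19 3-{[(1R,2R)-3-(benzyloxy)-1-(4-benzyloxy-3-methoxyphenyl)-1-hydroxypropan-2-yl]oxy}-4-fluorobenzonitrile
Product: 20 (2R,3R)-3-[(benzyloxy)methyl]-2-(4-benzyloxy-3-methoxyphenyl)-2,3-dihydro-1,4-benzodioxine-6-carbonitrile
Conditions: NaH, DMF (dilute), 0 → 60 °C
Reagents that add atoms: none
Why: Intramolecular SNAr, in which the benzylic alkoxide should displace the fluoride para to the nitrile through a Meisenheimer complex to close the six-membered dioxane with retention at both carbons, so the syn aldol pattern becomes the trans-2,3-disubstituted ring.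

Step 10
Reactants: 20 (2R,3R)-3-[(benzyloxy)methyl]-2-(4-benzyloxy-3-methoxyphenyl)-2,3-dihydro-1,4-benzodioxine-6-carbonitrile
Product: 22 (2R,3R)-3-[(benzyloxy)methyl]-2-(4-benzyloxy-3-methoxyphenyl)-2,3-dihydro-1,4-benzodioxine-6-carbaldehyde, via iminoalane 21 (not isolated)
Conditions: i-Bu2AlH, CH2Cl2, −78 °C; then 1 M HCl, 0 °C
Reagents that add atoms: water, O
Why: Partial reduction of the nitrile, in which a single hydride adds at low temperature and the aluminium imine is hydrolysed to the aldehyde on acidic work-up while the ethers are untouched.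

Step 11
Reactants: 22 (2R,3R)-3-[(benzyloxy)methyl]-2-(4-benzyloxy-3-methoxyphenyl)-2,3-dihydro-1,4-benzodioxine-6-carbaldehyde
Product: 23 (2R,3R)-3-[(benzyloxy)methyl]-2-(4-benzyloxy-3-methoxyphenyl)-6-ethynyl-2,3-dihydro-1,4-benzodioxine
Conditions: dimethyl (1-diazo-2-oxopropyl)phosphonate, K2CO3, MeOH/THF, rt
Reagents that add atoms: dimethyl (1-diazo-2-oxopropyl)phosphonate, COP(=O)(OC)C(=[N+]=[N-])C(C)=O
Why: Seyferth–Gilbert homologation in its Ohira–Bestmann form, in which the diazomethylphosphonate anion made in the flask olefinates the aldehyde and the diazoalkene loses N2 with a 1,2-shift to give the terminal alkyne under mild carbonate conditions.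

Step 12
Reactants: 23 (2R,3R)-3-[(benzyloxy)methyl]-2-(4-benzyloxy-3-methoxyphenyl)-6-ethynyl-2,3-dihydro-1,4-benzodioxine
Product: 25 3-[(2R,3R)-3-[(benzyloxy)methyl]-2-(4-benzyloxy-3-methoxyphenyl)-2,3-dihydro-1,4-benzodioxin-6-yl]prop-2-ynoic acid, via lithium acetylide 24 (not isolated)
Conditions: n-BuLi, THF, −78 °C; CO2 (g), −78 → 0 °C; then 1 M HCl to pH 2–3, 0 °C
Reagents that add atoms: carbon dioxide, O=C=O
Why: Deprotonation of the terminal alkyne and carboxylation of the acetylide with CO2 is the standard way to an arylpropiolic acid, and no other C–H in the molecule is acidic enough to compete at −78 °C.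

Step 13
Reactants: 25 3-[(2R,3R)-3-[(benzyloxy)methyl]-2-(4-benzyloxy-3-methoxyphenyl)-2,3-dihydro-1,4-benzodioxin-6-yl]prop-2-ynoic acid; 8 3,5-bis(benzyloxy)-2-(trimethylsilyl)phenyl trifluoromethanesulfonate
Product: 28 5,7-bis(benzyloxy)-2-[(2R,3R)-3-[(benzyloxy)methyl]-2-(4-benzyloxy-3-methoxyphenyl)-2,3-dihydro-1,4-benzodioxin-6-yl]-4H-chromen-4-one, via aryne 26 (not isolated), via hydroxyaryl ynone 27 (not isolated)
Conditions: 8 (1.5 equiv), CsF (4 equiv), THF, 125 °C, sealed tube
Reagents that add atoms: none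
Why: Fluoride removes the silyl group of 8 and triflate leaves to give aryne 26, and the caesium carboxylate of 25 adds through oxygen to the aryne carbon remote from the neighbouring benzyloxy group, because that inductively withdrawing oxygen distorts the triple bond so that negative charge develops on the carbon next to it. The aryl anion then attacks its own ester carbonyl (4-exo-trig) and the strained four-membered alkoxide opens to the o-acylphenoxide of ynone 27, a net insertion of the aryne into the acid C–O bond that forms O1–C8a and C4–C4a. The phenoxide adds to the β-carbon of the ynone in a 6-endo-dig oxa-Michael closure (O1–C2), and protonation at C3 completes the pyranone ring. The closest known reaction type is the fluoride-induced insertion of arynes into the C–O bond of carboxylic acids, which with arylpropiolic acids is known to continue to flavones. No stereocentre is formed, and the two in the dioxane ring lie far from every reacting atom. The step needs oxygen at C8a with acyl at C4a, which the benzyloxy group beside the aryne bond secures, and 6-endo rather than 5-exo closure, which the ynone polarity and the aprotic medium favour, while the hot alcohol-free conditions let acyl transfer outrun protonation of the aryl anion.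

Step 14
Reactants: 28 5,7-bis(benzyloxy)-2-[(2R,3R)-3-[(benzyloxy)methyl]-2-(4-benzyloxy-3-methoxyphenyl)-2,3-dihydro-1,4-benzodioxin-6-yl]-4H-chromen-4-one
Product: 30 5,7-bis(benzyloxy)-2-[(2R,3R)-3-[(benzyloxy)methyl]-2-(4-benzyloxy-3-methoxyphenyl)-2,3-dihydro-1,4-benzodioxin-6-yl]-3-hydroxy-4H-chromen-4-one, via flavone epoxide 29 (not isolated)
Conditions: DMDO (acetone solution), CH2Cl2, 0 °C → rt; concentrate; then p-TsOH·H2O (cat.), CH2Cl2, rt
Reagents that add atoms: dimethyldioxirane, CC1(C)OO1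
Why: Dioxirane epoxidation of the C2–C3 double bond of a 5-O-alkylated flavone followed by acid-catalysed opening at C2 to the oxocarbenium ion and loss of the C3 proton should give the 3-hydroxyflavone, the two epoxide stereocentres being transient.

Step 15
Reactants: 30 5,7-bis(benzyloxy)-2-[(2R,3R)-3-[(benzyloxy)methyl]-2-(4-benzyloxy-3-methoxyphenyl)-2,3-dihydro-1,4-benzodioxin-6-yl]-3-hydroxy-4H-chromen-4-one
Product: 31 3,5,7-trihydroxy-2-[(2R,3R)-2-(4-hydroxy-3-methoxyphenyl)-3-(hydroxymethyl)-2,3-dihydro-1,4-benzodioxin-6-yl]-4H-chromen-4-one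
Conditions: H2 (1 atm), Pd(OH)2/C, THF/MeOH, rt
Reagents that add atoms: none
Why: Catalytic hydrogenolysis should cleave the three aryl benzyl ethers and the primary alkyl benzyl ether, while the flavonol double bond and the much less reactive cyclic benzylic aryl ether of the dioxane survive at room temperature and atmospheric pressure.

**Compound list**

1 | 3,5-bis(benzyloxy)phenol | Oc1cc(OCc2ccccc2)cc(OCc2ccccc2)c1 | starting material
2 | 3,5-bis(benzyloxy)phenyl N-isopropylcarbamate | CC(C)NC(=O)Oc1cc(OCc2ccccc2)cc(OCc2ccccc2)c1 | intermediate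
3 | 3,5-bis(benzyloxy)phenyl N-isopropyl-N-(trimethylsilyl)carbamate (not isolated) | CC(C)N([Si](C)(C)C)C(=O)Oc1cc(OCc2ccccc2)cc(OCc2ccccc2)c1 | intermediate
4 | ortho-lithiated N-silyl carbamate (not isolated) | CC(C)N([Si](C)(C)C)C(=O)Oc1cc(OCc2ccccc2)cc(OCc2ccccc2)c1[Li] | intermediate
5 | 3,5-bis(benzyloxy)-2-(trimethylsilyl)phenyl N-isopropyl-N-(trimethylsilyl)carbamate (not isolated) | CC(C)N([Si](C)(C)C)C(=O)Oc1cc(OCc2ccccc2)cc(OCc2ccccc2)c1[Si](C)(C)C | intermediate
6 | 3,5-bis(benzyloxy)-2-(trimethylsilyl)phenyl N-isopropylcarbamate | CC(C)NC(=O)Oc1cc(OCc2ccccc2)cc(OCc2ccccc2)c1[Si](C)(C)C | intermediate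
7 | 3,5-bis(benzyloxy)-2-(trimethylsilyl)phenol (not isolated) | Oc1cc(OCc2ccccc2)cc(OCc2ccccc2)c1[Si](C)(C)C | intermediate
8 | 3,5-bis(benzyloxy)-2-(trimethylsilyl)phenyl trifluoromethanesulfonate | C[Si](C)(C)c1c(OCc2ccccc2)cc(OCc2ccccc2)cc1OS(=O)(=O)C(F)(F)F | intermediate
9 | (S)-4-benzyloxazolidin-2-one | O=C1N[C@@H](Cc2ccccc2)CO1 | starting material
10 | (S)-4-benzyl-3-(bromoacetyl)oxazolidin-2-one | O=C(CBr)N1[C@@H](Cc2ccccc2)COC1=O | intermediate
11 | 4-fluoro-3-hydroxybenzonitrile | N#Cc1ccc(F)c(O)c1 | starting material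
12 | (S)-4-benzyl-3-[(5-cyano-2-fluorophenoxy)acetyl]oxazolidin-2-one | N#Cc1ccc(F)c(OCC(=O)N2[C@@H](Cc3ccccc3)COC2=O)c1 | intermediate
13 | 4-(benzyloxy)-3-methoxybenzaldehyde | COc1cc(C=O)ccc1OCc1ccccc1 | starting material
14 | Z dibutylboron enolate of 12 (not isolated) | CCCCB(CCCC)O/C(=C\Oc1cc(C#N)ccc1F)N1[C@@H](Cc2ccccc2)COC1=O | intermediate
15 | O-dibutylboryl aldolate of 16 (not isolated) | COc1cc([C@@H](OB(CCCC)CCCC)[C@H](Oc2cc(C#N)ccc2F)C(=O)N2[C@@H](Cc3ccccc3)COC2=O)ccc1OCc1ccccc1 | intermediate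
16 | (4S)-4-benzyl-3-[(2S,3R)-3-(4-benzyloxy-3-methoxyphenyl)-2-(5-cyano-2-fluorophenoxy)-3-hydroxypropanoyl]oxazolidin-2-one | COc1cc([C@@H](O)[C@H](Oc2cc(C#N)ccc2F)C(=O)N2[C@@H](Cc3ccccc3)COC2=O)ccc1OCc1ccccc1 | intermediate
17 | 3-{[(1R,2R)-1-(4-benzyloxy-3-methoxyphenyl)-1,3-dihydroxypropan-2-yl]oxy}-4-fluorobenzonitrile | COc1cc([C@@H](O)[C@H](Oc2cc(C#N)ccc2F)CO)ccc1OCc1ccccc1 | intermediate
18 | 2,2-dibutyl-1,3,2-dioxastannane (stannylene acetal) of diol 17, monomer (not isolated) | CCCC[Sn]1(CCCC)OC[C@@H](Oc2cc(C#N)ccc2F)[C@@H](c2ccc(OCc3ccccc3)c(OC)c2)O1 | intermediate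
19 | 3-{[(1R,2R)-3-(benzyloxy)-1-(4-benzyloxy-3-methoxyphenyl)-1-hydroxypropan-2-yl]oxy}-4-fluorobenzonitrile | COc1cc([C@@H](O)[C@H](Oc2cc(C#N)ccc2F)COCc2ccccc2)ccc1OCc1ccccc1 | intermediate
20 | (2R,3R)-3-[(benzyloxy)methyl]-2-(4-benzyloxy-3-methoxyphenyl)-2,3-dihydro-1,4-benzodioxine-6-carbonitrile | COc1cc([C@H]2Oc3ccc(C#N)cc3O[C@@H]2COCc2ccccc2)ccc1OCc1ccccc1 | intermediate
21 | N-(diisobutylalumanyl)imine of aldehyde 22 (not isolated) | COc1cc([C@H]2Oc3ccc(C=N[Al](CC(C)C)CC(C)C)cc3O[C@@H]2COCc2ccccc2)ccc1OCc1ccccc1 | intermediate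
22 | (2R,3R)-3-[(benzyloxy)methyl]-2-(4-benzyloxy-3-methoxyphenyl)-2,3-dihydro-1,4-benzodioxine-6-carbaldehyde | COc1cc([C@H]2Oc3ccc(C=O)cc3O[C@@H]2COCc2ccccc2)ccc1OCc1ccccc1 | intermediate
23 | (2R,3R)-3-[(benzyloxy)methyl]-2-(4-benzyloxy-3-methoxyphenyl)-6-ethynyl-2,3-dihydro-1,4-benzodioxine | COc1cc([C@H]2Oc3ccc(C#C)cc3O[C@@H]2COCc2ccccc2)ccc1OCc1ccccc1 | intermediate
24 | lithium acetylide of 23 (not isolated) | COc1cc([C@H]2Oc3ccc(C#C[Li])cc3O[C@@H]2COCc2ccccc2)ccc1OCc1ccccc1 | intermediate
25 | 3-[(2R,3R)-3-[(benzyloxy)methyl]-2-(4-benzyloxy-3-methoxyphenyl)-2,3-dihydro-1,4-benzodioxin-6-yl]prop-2-ynoic acid | COc1cc([C@H]2Oc3ccc(C#CC(=O)O)cc3O[C@@H]2COCc2ccccc2)ccc1OCc1ccccc1 | intermediate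
26 | 3,5-bis(benzyloxy)benzyne (not isolated) | C1#CC(OCc2ccccc2)=CC(OCc2ccccc2)=C1 | intermediate
27 | 1-[2,4-bis(benzyloxy)-6-hydroxyphenyl]-3-[(2R,3R)-3-[(benzyloxy)methyl]-2-(4-benzyloxy-3-methoxyphenyl)-2,3-dihydro-1,4-benzodioxin-6-yl]prop-2-yn-1-one (not isolated) | COc1cc([C@H]2Oc3ccc(C#CC(=O)c4c(O)cc(OCc5ccccc5)cc4OCc4ccccc4)cc3O[C@@H]2COCc2ccccc2)ccc1OCc1ccccc1 | intermediate
28 | 5,7-bis(benzyloxy)-2-[(2R,3R)-3-[(benzyloxy)methyl]-2-(4-benzyloxy-3-methoxyphenyl)-2,3-dihydro-1,4-benzodioxin-6-yl]-4H-chromen-4-one | COc1cc([C@H]2Oc3ccc(-c4cc(=O)c5c(OCc6ccccc6)cc(OCc6ccccc6)cc5o4)cc3O[C@@H]2COCc2ccccc2)ccc1OCc1ccccc1 | intermediate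
29 | 2,3-epoxide of flavone 28, two diastereomers at the epoxide carbons (not isolated) | COc1cc([C@H]2Oc3ccc(C45Oc6cc(OCc7ccccc7)cc(OCc7ccccc7)c6C(=O)C4O5)cc3O[C@@H]2COCc2ccccc2)ccc1OCc1ccccc1 | intermediate
30 | 5,7-bis(benzyloxy)-2-[(2R,3R)-3-[(benzyloxy)methyl]-2-(4-benzyloxy-3-methoxyphenyl)-2,3-dihydro-1,4-benzodioxin-6-yl]-3-hydroxy-4H-chromen-4-one | COc1cc([C@H]2Oc3ccc(-c4oc5cc(OCc6ccccc6)cc(OCc6ccccc6)c5c(=O)c4O)cc3O[C@@H]2COCc2ccccc2)ccc1OCc1ccccc1 | intermediate
31 | 3,5,7-trihydroxy-2-[(2R,3R)-2-(4-hydroxy-3-methoxyphenyl)-3-(hydroxymethyl)-2,3-dihydro-1,4-benzodioxin-6-yl]-4H-chromen-4-one | COc1cc([C@H]2Oc3ccc(-c4oc5cc(O)cc(O)c5c(=O)c4O)cc3O[C@@H]2CO)ccc1O | target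

**Count and risks**

Total step count: 15. Longest linear sequence: 12 steps (steps 4–15, from oxazolidinone 9); the aryne precursor branch (steps 1–3) joins at step 13.

Steps most likely to fail:

1. Step 13 (aryne insertion and ring closure). The aryl anion may be protonated before it transfers the acyl group, so the sequence stops at O-arylation. The propiolate may also decarboxylate at 125 °C, or the phenoxide may close 5-exo to the aurone. Fallback, leaving the aryne: aldehyde 22 is condensed (Claisen–Schmidt; KOH, EtOH/THF, rt) with purchased 1-[2,4-bis(benzyloxy)-6-hydroxyphenyl]ethanone (CC(=O)c1c(O)cc(OCc2ccccc2)cc1OCc1ccccc1) to give the 2'-hydroxychalcone F1. Oxidative cyclisation of F1 with I2 (cat.) in DMSO at 120 °C should then give flavone 28, where the route resumes.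

2. Step 14 (epoxidation and opening). Epoxidation of the electron-poor double bond may be slow, so the excess dioxirane starts to oxidise benzylic C–H bonds (benzyl ethers, dioxane C2–H) or the electron-rich rings. Fallback, replacing the oxidation by a metalation: flavone 28 is lithiated at C3 with LiN(i-Pr)2 in THF at −78 °C and trapped with B(OMe)3 to give the 3-(dimethoxyboryl)flavone F2, which is not isolated. Oxidation of F2 with H2O2/AcOH at 0 °C should give flavonol 30, where the route resumes.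

3. Step 8 (tin-mediated benzylation). Regiocontrol may be incomplete, with benzylation of the benzylic hydroxyl or of both hydroxyls, or the tin alkoxide may displace the fluoride early through the primary oxygen. Fallback, closing the ring before benzylation under a temporary protecting group: diol 17 is tritylated (TrCl, Et3N, DMAP, CH2Cl2) to the primary trityl ether F3. Closure with NaH in DMF, as in step 9, gives the tritylated benzodioxane nitrile F4, and p-TsOH·H2O in MeOH/CH2Cl2 removes the trityl group to give the primary alcohol F5. Benzylation of F5 (NaH, BnBr, Bu4NI, THF) should give nitrile 20, where the route resumes.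

**Further compounds**

F1 | step 13 | (E)-1-[2,4-bis(benzyloxy)-6-hydroxyphenyl]-3-[(2R,3R)-3-[(benzyloxy)methyl]-2-(4-benzyloxy-3-methoxyphenyl)-2,3-dihydro-1,4-benzodioxin-6-yl]prop-2-en-1-one | COc1cc([C@H]2Oc3ccc(/C=C/C(=O)c4c(O)cc(OCc5ccccc5)cc4OCc4ccccc4)cc3O[C@@H]2COCc2ccccc2)ccc1OCc1ccccc1
F2 | step 14 | 3-(dimethoxyboryl) derivative of flavone 28 | COc1cc([C@H]2Oc3ccc(-c4oc5cc(OCc6ccccc6)cc(OCc6ccccc6)c5c(=O)c4B(OC)OC)cc3O[C@@H]2COCc2ccccc2)ccc1OCc1ccccc1
F3 | step 8 | 3-{[(1R,2R)-1-(4-benzyloxy-3-methoxyphenyl)-1-hydroxy-3-(trityloxy)propan-2-yl]oxy}-4-fluorobenzonitrile | COc1cc([C@@H](O)[C@H](Oc2cc(C#N)ccc2F)COC(c2ccccc2)(c2ccccc2)c2ccccc2)ccc1OCc1ccccc1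
F4 | step 8 | (2R,3R)-2-(4-benzyloxy-3-methoxyphenyl)-3-[(trityloxy)methyl]-2,3-dihydro-1,4-benzodioxine-6-carbonitrile | COc1cc([C@H]2Oc3ccc(C#N)cc3O[C@@H]2COC(c2ccccc2)(c2ccccc2)c2ccccc2)ccc1OCc1ccccc1
F5 | step 8 | (2R,3R)-2-(4-benzyloxy-3-methoxyphenyl)-3-(hydroxymethyl)-2,3-dihydro-1,4-benzodioxine-6-carbonitrile | COc1cc([C@H]2Oc3ccc(C#N)cc3O[C@@H]2CO)ccc1OCc1ccccc1
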